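**Plan**

1. Numbering: seven-membered ring C10 (=C20H2), C1, C2, C3, C4 (CMe2), C5, C9; cyclopentane C5–C6–C7–C8(CH3)–C9; side chain C8–C14(C15H2OAc)–C13; lactone C13–C12H2–O–C16(=O)–C11H2.
2. Retrosynthesis: C10=C20 (from a C10 ketone), the second C4 methyl (from a C3=C4 alkene), the C10–C4 bond of a cyclobutane C10–C4–C5–C9 (a fragmentation run backwards), then C9–C10 and C4–C5 ([2+2]); in the side chain C13–C12, C11=C13, C14–C15 and C8–C14.
3. Enabling feature: on the cis-fused bond C5–C9, C9 carries the carbonyl-level carbon C10 and C5 the quaternary C4, and C10 and C4 are also linked through C1–C2–C3. A C10–C4 bond therefore closes a cyclobutane fused to two five-membered rings, which is the photoadduct of a cyclopentene with the enol acetate of 2-methylcyclopentane-1,3-dione.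
4. Forward order: cyclopentene with quaternary C8 (Claisen, C8–C14 bond); side chain (C15, then C11/C16, then C12) and γ-lactone; cyclobutane by photocycloaddition; seven-membered ring by fragmentation; gem-dimethyl; exocyclic methylene.
5. Stereochemistry: C8 from a CBS reduction relayed by a suprafacial [3,3] shift; C14 from an oxazolidinone auxiliary; C13 by anti addition on a δ-lactone; C5 and C9 from cycloaddition on the alkene face of the C8 methyl, away from the branched C14 arm.

Key step: step 15

Assumption: PtO2/H2 in acetic acid (step 20) is taken to reduce the hindered C10 ketone along with the cyclopropane, so a re-oxidation (step 21) is planned.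

**Route**

Step 1
Reactants: 1 3-methylcyclopent-2-en-1-one
Product: 2 (S)-3-methylcyclopent-2-en-1-ol
Conditions: (R)-1-methyl-3,3-diphenyltetrahydro-1H,3H-pyrrolo[1,2-c][1,3,2]oxazaborole (10 mol%), BH3·SMe2, THF, −20 °C; MeOH quench
Reagents that add atoms: none
Why: Corey–Bakshi–Shibata reduction, in which the oxazaborolidine binds the carbonyl with the alkenyl side as the large group and delivers hydride to one face, which should set the carbinol carbon (future C5) as S; the volatile, acid-sensitive alcohol is used as a solution.

Step 2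
Reactants: 2 (S)-3-methylcyclopent-2-en-1-ol
Product: 3 (S)-3-methylcyclopent-2-en-1-yl acetate
Conditions: Ac2O, Et3N, 4-(dimethylamino)pyridine (cat.), CH2Cl2, 0 °C
Reagents that add atoms: acetic anhydride, CC(=O)OC(C)=O
Why: Nucleophile-catalysed O-acylation under basic conditions, which avoids ionisation of the tertiary-allylic system and leaves the stereocentre untouched.

Step 3
Reactants: 3 (S)-3-methylcyclopent-2-en-1-yl acetate
Product: 6 (S)-2-(1-methylcyclopent-2-en-1-yl)acetic acid, via silyl ketene acetal 4 (not isolated), via silyl ester 5 (not isolated)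
Conditions: LiN(i-Pr)2, THF, −78 °C; Me3SiCl; −78 → 60 °C; 1 M HCl
Reagents that add atoms: none
Why: Ireland–Claisen rearrangement, whose suprafacial [3,3] shift forms C8–C14 on the ring face that carried the C–O bond, so the carbinol stereocentre is exchanged for quaternary C8 (S) and the double bond moves to C5=C9.

Step 4
Reactants: 6 (S)-2-(1-methylcyclopent-2-en-1-yl)acetic acid; 7 (S)-4-benzyloxazolidin-2-one
Product: 9 (S)-4-benzyl-3-[2-((S)-1-methylcyclopent-2-en-1-yl)acetyl]oxazolidin-2-one, via mixed anhydride 8 (not isolated)
Conditions: t-BuCOCl, Et3N, THF, −20 °C; then LiCl, 7, rt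
Reagents that add atoms: none
Why: N-acylation of the oxazolidinone through the pivalic mixed anhydride, which is attacked at the less hindered acyl carbon; no stereocentre is formed.

Step 5
Reactants: 9 (S)-4-benzyl-3-[2-((S)-1-methylcyclopent-2-en-1-yl)acetyl]oxazolidin-2-one
Product: 10 hydroxymethyl imide (imide 9 with CH2OH on C14; C14 as in the target)
Conditions: TiCl4, i-Pr2NEt, CH2Cl2, 0 °C; then 1,3,5-trioxane, TiCl4, 0 °C
Reagents that add atoms: 1,3,5-trioxane, C1OCOCO1
Why: Evans hydroxymethylation of the chelated (Z)-titanium enolate, where the formaldehyde–TiCl4 complex should attack the enolate face opposite the benzyl group and so set C14 under auxiliary control, overriding the neighbouring quaternary C8.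

Step 6
Reactants: 10 hydroxymethyl imide
Product: 11 silyl ether imide (C15–OTBS)
Conditions: t-BuMe2SiCl, imidazole, DMF, rt
Reagents that add atoms: tert-butyldimethylsilyl chloride, CC(C)(C)[Si](C)(C)Cl
Why: Standard silylation of the primary alcohol, which blocks retro-aldol loss of formaldehyde and differentiates C15 from the acyl carbon C13.

Step 7
Reactants: 11 silyl ether imide
Product: 12 S-ethyl 3-[(tert-butyldimethylsilyl)oxy]-2-(1-methylcyclopent-2-en-1-yl)propanethioate (C8 and C14 as in 11)
Conditions: EtSH, n-BuLi, THF, 0 °C
Reagents that add atoms: ethanethiol, CCS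
Why: Thiolate cleavage of the imide, which attacks the exocyclic carbonyl even of a hindered acyl group (where hydride reagents tend to open the oxazolidinone ring) and is too weakly basic to enolise C14; auxiliary 7 is recovered.

Step 8
Reactants: 12 thioester
Product: 13 3-[(tert-butyldimethylsilyl)oxy]-2-(1-methylcyclopent-2-en-1-yl)propanal (C8 and C14 as in 11)
Conditions: i-Bu2AlH, CH2Cl2, −78 °C
Reagents that add atoms: none
Why: Partial reduction of a thioester to the aldehyde through a tetrahedral aluminium hemithioacetal that is stable at low temperature, so C14 (α to the new aldehyde) should not epimerise.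

Step 9
Reactants: 13 aldehyde
Product: 14 methyl (Z)-5-[(tert-butyldimethylsilyl)oxy]-4-(1-methylcyclopent-2-en-1-yl)pent-2-enoate
Conditions: (CF3CH2O)2P(O)CH2CO2Me, KN(SiMe3)2, 18-crown-6, THF, −78 °C
Reagents that add atoms: methyl bis(2,2,2-trifluoroethyl)phosphonoacetate, COC(=O)CP(=O)(OCC(F)(F)F)OCC(F)(F)F
Why: Still–Gennari olefination, in which the electron-poor phosphonate and the dissociated potassium enolate make oxaphosphetane formation kinetically controlled, which should give the (Z)-enoate (C13=C11) needed for ring closure.

Step 10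
Reactants: 14 (Z)-enoate
Product: 16 5-(1-methylcyclopent-2-en-1-yl)-5,6-dihydro-2H-pyran-2-one (lactone C5 = C14), via hydroxy ester 15 (not isolated)
Conditions: (+)-camphor-10-sulfonic acid (cat.), MeOH, rt; then PhMe, 60 °C
Reagents that add atoms: none
Why: Acid-mediated desilylation followed by lactonisation of the C15 hydroxyl onto the cis-disposed ester, giving the α,β-unsaturated δ-lactone without touching C14.

Step 11
Reactants: 16 unsaturated δ-lactone
Product: 17 trans-4-{[dimethyl(propan-2-yloxy)silyl]methyl}-5-(1-methylcyclopent-2-en-1-yl)oxan-2-one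
Conditions: (i-PrO)Me2SiCH2MgCl, CuBr·SMe2 (20 mol%), THF, −40 → −10 °C
Reagents that add atoms: [dimethyl(propan-2-yloxy)silyl]methylmagnesium chloride, CC(C)O[Si](C)(C)C[Mg]Cl
Why: Copper-catalysed conjugate addition of Tamao's hydroxymethyl anion equivalent, which should enter C13 anti to the bulky ring substituent on the adjacent C14 (1,2-induction on the half-chair lactone) and so set C13 trans to it.

Step 12
Reactants: 17 silylmethyl δ-lactone
Product: 19 4-[2-hydroxy-1-(1-methylcyclopent-2-en-1-yl)ethyl]oxolan-2-one (C8, C13, C14 as in the target), via hydroxymethyl lactone 18 (not isolated)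
Conditions: 30% H2O2, KF, KHCO3, THF/MeOH, rt; then pyridinium p-toluenesulfonate, CH2Cl2, rt
Reagents that add atoms: hydrogen peroxide, OO
Why: Tamao oxidation converts C12–Si into C12–OH, and this primary hydroxyl then translactonises onto C16 because the γ-lactone is favoured over the δ-lactone, which releases the C15 hydroxyl; no stereocentre is involved.

Step 13
Reactants: 19 γ-lactone alcohol
Product: 20 2-(1-methylcyclopent-2-en-1-yl)-2-(5-oxooxolan-3-yl)ethyl acetate (C8, C13, C14 as in the target)
Conditions: Ac2O, pyridine, 4-(dimethylamino)pyridine (cat.), CH2Cl2, rt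
Reagents that add atoms: acetic anhydride, CC(=O)OC(C)=O
Why: Routine acetylation of the primary alcohol, which completes the side chain and makes the C8 arm a large branched group for the cycloaddition.

Step 14
Reactants: 21 2-methylcyclopentane-1,3-dione
Product: 22 3-acetoxy-2-methylcyclopent-2-en-1-one
Conditions: AcCl, pyridine, CH2Cl2, 0 °C
Reagents that add atoms: acetyl chloride, CC(Cl)=O
Why: O-acylation of the fully enolised 1,3-dione (a vinylogous acid) gives the enol acetate, which holds the enone in one tautomer.

Step 15
Reactants: 20 cyclopentene with the complete side chain; 22 3-acetoxy-2-methylcyclopent-2-en-1-one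
Product: 23 tricyclic photoadduct (cyclobutane C10–C4–C5–C9 fused cis-anti-cis to the cyclopentane and to a cyclopentanone; OAc on C10, CH3 on C4, ketone at C3)
Conditions: hν (medium-pressure Hg lamp, Pyrex, λ > 300 nm), 22 (4 equiv), degassed CH2Cl2, −20 °C
Reagents that add atoms: none
Why: The triplet state of enone 22 adds to the cyclopentene through a 1,4-biradical that collapses to the cyclobutane C10–C4–C5–C9, which is the de Mayo variant of the enone–alkene [2+2] photocycloaddition known for enol acetates of cyclic 1,3-diones and cyclopentenes. The four-membered ring closes by stepwise [2+2] (radical recombination), and its size forces cis fusion both at C5–C9 and at C4–C10, with the two five-membered rings anti across the cyclobutane. C5 and C9 are set by the alkene face that is attacked: quaternary C8 covers one face with the branched C14 arm (acetoxymethyl and lactone) and leaves the face of its methyl group open, so C10 and C4 should enter cis to that methyl. C10 and C4 are stereogenic only while the cyclobutane exists and are cleared in steps 18 and 20. The step needs orientation as well as facial selectivity: C10, which carries only O and CH2, should tolerate the neopentyl carbon C9 better than C4 with its methyl and carbonyl substituents, which goes to the unhindered C5. Acetate and lactone do not absorb above 300 nm, and the excess of 22 keeps the valuable alkene from being consumed in side reactions.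

Step 16
Reactants: 23 tricyclic photoadduct
Product: 24 C3 alcohol (OH on the concave face, cis to C5 across the five-membered ring)
Conditions: NaBH4, MeOH/CH2Cl2, −20 °C
Reagents that add atoms: none
Why: Chemoselective borohydride reduction of the only ketone while C10 is still masked as its tertiary acetate, which differentiates C3 from C10; hydride should arrive on the convex face (the concave face is blocked by H5 of the cyclobutane), placing the hydroxyl cis to C5.

Step 17
Reactants: 24 C3 alcohol
Product: 25 C3 methanesulfonate (same configuration)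
Conditions: MeSO2Cl, Et3N, CH2Cl2, 0 °C
Reagents that add atoms: methanesulfonyl chloride, CS(Cl)(=O)=O
Why: Sulfonylation via the sulfene, which tolerates the hindered neopentyl-type secondary alcohol and retains configuration at C3.

Step 18
Reactants: 25 C3 methanesulfonate
Product: 28 cycloheptenone acetate (C10 ketone, C3=C4 alkene with CH3 on C4, C15 acetate, cis ring fusion), via cyclobutanol 26 (not isolated), via hydroxy ketone 27 (not isolated)
Conditions: NaOMe, MeOH, 0 °C → rt; AcOH, then pyridinium p-toluenesulfonate, CH2Cl2; then Ac2O, pyridine, 4-(dimethylamino)pyridine (cat.)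
Reagents that add atoms: acetic anhydride, CC(=O)OC(C)=O
Why: Grob (Wharton-type) fragmentation of a 1,3-hydroxy sulfonate: methanolysis of the acetates frees the C10 alkoxide, whose push breaks the strained C10–C4 bond as the sulfonate leaves from C3, giving the C10 ketone and the ring (Z) alkene C3=C4. The acid treatment relactonises any opened γ-lactone and the C15 hydroxyl is re-acetylated; C5 and C9 are untouched.

Step 19
Reactants: 28 cycloheptenone acetate
Product: 29 cyclopropane (CH2 bridging C3 and C4 on the face of H5)
Conditions: Et2Zn, CH2I2, CH2Cl2, 0 °C → rt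
Reagents that add atoms: diiodomethane, ICI
Why: Simmons–Smith cyclopropanation (Furukawa variant) of the electron-rich trisubstituted alkene, stereospecific and expected from the convex face; the configuration at C3 and C4 is of no consequence because both centres lose their stereogenicity in step 20.

Step 20
Reactants: 29 cyclopropane
Product: 30 4,4-dimethyl C10 alcohol (mixture of C10 epimers)
Conditions: H2 (3 atm), PtO2, AcOH, rt
Reagents that add atoms: none
Why: Catalytic hydrogenolysis of the cyclopropane at its least hindered bond (C3–CH2), the classical route to a gem-dimethyl group, which makes C3 a methylene and the bridging carbon the second methyl on C4; the ketone is expected to be reduced as well.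

Step 21
Reactants: 30 C10 alcohol (epimers)
Product: 31 4,4-dimethyl C10 ketone
Conditions: Dess–Martin periodinane, NaHCO3, CH2Cl2, rt
Reagents that add atoms: none
Why: Dess–Martin oxidation converges both carbinol epimers on the ketone under buffered conditions that should not epimerise C9.

Step 22
Reactants: 31 4,4-dimethyl C10 ketone
Product: 32 target compound (CNP0235949.1)
Conditions: Zn, CH2Br2, TiCl4, THF/CH2Cl2, 0 °C → rt
Reagents that add atoms: dibromomethane, BrCBr
Why: Takai–Lombardo methylenation, a non-basic titanium–zinc carbenoid that converts hindered, enolisable ketones without epimerising the α-centre (C9) and leaves the acetate and lactone alone.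

**Compound list**

1 | 3-methylcyclopent-2-en-1-one | CC1=CC(=O)CC1 | starting material
2 | (S)-3-methylcyclopent-2-en-1-ol | CC1=C[C@@H](O)CC1 | intermediate
3 | (S)-3-methylcyclopent-2-en-1-yl acetate | CC1=C[C@@H](OC(C)=O)CC1 | intermediate
4 | trimethylsilyl ketene acetal of 3 (not isolated) | CC1=C[C@@H](OC(=C)O[Si](C)(C)C)CC1 | intermediate
5 | trimethylsilyl (S)-2-(1-methylcyclopent-2-en-1-yl)acetate (not isolated) | C[C@@]1(CC(=O)O[Si](C)(C)C)CCC=C1 | intermediate
6 | (S)-2-(1-methylcyclopent-2-en-1-yl)acetic acid | C[C@@]1(CC(O)=O)CCC=C1 | intermediate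
7 | (S)-4-benzyloxazolidin-2-one | O=C1N[C@@H](Cc2ccccc2)CO1 | starting material
8 | pivalic mixed anhydride of 6 (not isolated) | C[C@@]1(CC(=O)OC(=O)C(C)(C)C)CCC=C1 | intermediate
9 | (S)-4-benzyl-3-[2-((S)-1-methylcyclopent-2-en-1-yl)acetyl]oxazolidin-2-one | C[C@@]1(CC(=O)N2[C@@H](Cc3ccccc3)COC2=O)CCC=C1 | intermediate
10 | hydroxymethyl imide (CH2OH on C14) | C[C@@]1([C@H](CO)C(=O)N2[C@@H](Cc3ccccc3)COC2=O)CCC=C1 | intermediate
11 | silyl ether imide (C15–OTBS) | C[C@@]1([C@H](CO[Si](C)(C)C(C)(C)C)C(=O)N2[C@@H](Cc3ccccc3)COC2=O)CCC=C1 | intermediate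
12 | S-ethyl thioester | C[C@@]1([C@H](CO[Si](C)(C)C(C)(C)C)C(=O)SCC)CCC=C1 | intermediate
13 | C13 aldehyde | C[C@@]1([C@H](CO[Si](C)(C)C(C)(C)C)C=O)CCC=C1 | intermediate
14 | methyl (Z)-enoate | C[C@@]1([C@H](CO[Si](C)(C)C(C)(C)C)/C=C\C(=O)OC)CCC=C1 | intermediate
15 | methyl (Z)-5-hydroxy-4-(1-methylcyclopent-2-en-1-yl)pent-2-enoate (not isolated) | C[C@@]1([C@H](CO)/C=C\C(=O)OC)CCC=C1 | intermediate
16 | 5-(1-methylcyclopent-2-en-1-yl)-5,6-dihydro-2H-pyran-2-one | C[C@@]1([C@@H]2COC(=O)C=C2)CCC=C1 | intermediate
17 | trans-4-(silylmethyl) δ-lactone | C[C@@]1([C@@H]2COC(=O)C[C@H]2C[Si](C)(C)OC(C)C)CCC=C1 | intermediate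
18 | trans-4-(hydroxymethyl) δ-lactone (not isolated) | C[C@@]1([C@@H]2COC(=O)C[C@H]2CO)CCC=C1 | intermediate
19 | γ-lactone alcohol | C[C@@]1([C@H](CO)[C@@H]2COC(=O)C2)CCC=C1 | intermediate
20 | 2-(1-methylcyclopent-2-en-1-yl)-2-(5-oxooxolan-3-yl)ethyl acetate | C[C@@]1([C@H](COC(C)=O)[C@@H]2COC(=O)C2)CCC=C1 | intermediate
21 | 2-methylcyclopentane-1,3-dione | CC1C(=O)CCC1=O | starting material
22 | 3-acetoxy-2-methylcyclopent-2-en-1-one | CC1=C(OC(C)=O)CCC1=O | intermediate
23 | tricyclic photoadduct | CC(=O)O[C@]12CCC(=O)[C@@]1(C)[C@@H]1CC[C@@](C)([C@H](COC(C)=O)[C@@H]3COC(=O)C3)[C@@H]12 | intermediate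
24 | C3 alcohol of 23 | CC(=O)O[C@]12CC[C@@H](O)[C@@]1(C)[C@@H]1CC[C@@](C)([C@H](COC(C)=O)[C@@H]3COC(=O)C3)[C@@H]12 | intermediate
25 | C3 methanesulfonate | CC(=O)O[C@]12CC[C@@H](OS(C)(=O)=O)[C@@]1(C)[C@@H]1CC[C@@](C)([C@H](COC(C)=O)[C@@H]3COC(=O)C3)[C@@H]12 | intermediate
26 | deacetylated cyclobutanol (not isolated) | O[C@]12CC[C@@H](OS(C)(=O)=O)[C@@]1(C)[C@@H]1CC[C@@](C)([C@H](CO)[C@@H]3COC(=O)C3)[C@@H]12 | intermediate
27 | hydroxy cycloheptenone (not isolated) | O=C1CCC=C(C)[C@@H]2CC[C@@](C)([C@H](CO)[C@@H]3COC(=O)C3)[C@H]12 | intermediate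
28 | cycloheptenone acetate | O=C1CCC=C(C)[C@@H]2CC[C@@](C)([C@H](COC(C)=O)[C@@H]3COC(=O)C3)[C@H]12 | intermediate
29 | C3–C4 cyclopropane | O=C1CC[C@H]3C[C@@]3(C)[C@@H]2CC[C@@](C)([C@H](COC(C)=O)[C@@H]4COC(=O)C4)[C@H]12 | intermediate
30 | 4,4-dimethyl C10 alcohol (C10 epimers, C10 left undefined) | OC1CCCC(C)(C)[C@@H]2CC[C@@](C)([C@H](COC(C)=O)[C@@H]3COC(=O)C3)[C@H]12 | intermediate
31 | 4,4-dimethyl C10 ketone | O=C1CCCC(C)(C)[C@@H]2CC[C@@](C)([C@H](COC(C)=O)[C@@H]3COC(=O)C3)[C@H]12 | intermediate
32 | CNP0235949.1 | C=C1CCCC(C)(C)[C@@H]2CC[C@@](C)([C@H](COC(C)=O)[C@@H]3COC(=O)C3)[C@H]12 | target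

**Step count and risks**

Total steps: 22. Longest linear sequence: 21 steps (steps 1–13 and 15–22); step 14 makes the second photo-component in one step.

Steps most likely to fail:

1. Step 15. The enone may add in the reversed orientation (methyl-bearing carbon to C9), or partly on the face of the C14 arm, because both selectivities rest on steric differences at C8. Fallback, setting out from 20: allylic oxidation of the only allylic methylene (C6) with t-BuOOH and Rh2(caprolactamate)4 would give the 4-methyl-4-substituted cyclopent-2-en-1-one F1, in which C9 is the β-carbon of an enone. Irradiated above 340 nm with excess 22, F1 is the absorbing partner and 22 a donor-substituted alkene; the head-to-tail rule of enone photocycloaddition then puts the acetoxy-bearing C10 on the β-carbon C9 and C4 on C5 for electronic reasons, giving the diketone adduct F2. Its C6 carbonyl, the only one without a fully substituted α-carbon, is condensed with p-toluenesulfonylhydrazide to the C6 tosylhydrazone F3 and reduced with catecholborane (then NaOAc), which brings the route back at 23.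

2. Step 18. The C10 alkoxide may displace the sulfonate (oxetane formation), or step 16 may deliver mainly the C3 epimer whose C–O bond cannot align with C4–C10, so that fragmentation is slow. Fallback, setting out from 23: NaOMe in MeOH followed by re-acetylation opens the cyclobutane by the classical retro-aldol path to the 3,10-dione F4 (C4 as CH(CH3), either epimer). Its C3 carbonyl, flanked by CH(CH3) and CH2 and remote from C8, is triflated under equilibrating conditions (Tf2O, 2,6-di-tert-butyl-4-methylpyridine) to the tetrasubstituted C3=C4 enol triflate F5. Reduction with Pd(OAc)2, PPh3, HCO2H and Bu3N then rejoins the route at 28.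

3. Step 11. The bulky organocopper reagent may add slowly, or at the lactone carbonyl, next to the neopentyl carbon C14. Fallback, setting out from 16: base-catalysed Michael addition of nitromethane (1,8-diazabicyclo[5.4.0]undec-7-ene, MeCN), a small nucleophile that should still enter anti to the C14 substituent, gives the trans-4-(nitromethyl) lactone F6. A Nef reaction with aqueous TiCl3 (NH4OAc buffer) gives the trans-4-formyl lactone F7, and NaBH4 in MeOH reduces it to 18, which is carried to 19 by the acid treatment of step 12.

Further compounds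
F1 | step 15 | 4-methyl-4-[2-acetoxy-1-(5-oxooxolan-3-yl)ethyl]cyclopent-2-en-1-one (20 oxidised at C6) | C[C@@]1([C@H](COC(C)=O)[C@@H]2COC(=O)C2)CC(=O)C=C1
F2 | step 15 | photoadduct 23 carrying an additional C6 ketone | CC(=O)O[C@]12CCC(=O)[C@@]1(C)[C@@H]1C(=O)C[C@@](C)([C@H](COC(C)=O)[C@@H]3COC(=O)C3)[C@@H]12
F3 | step 15 | C6 p-toluenesulfonylhydrazone of F2 | CC(=O)O[C@]12CCC(=O)[C@@]1(C)[C@@H]1C(=NNS(=O)(=O)c4ccc(C)cc4)C[C@@](C)([C@H](COC(C)=O)[C@@H]3COC(=O)C3)[C@@H]12
F4 | step 18 | 3,10-dione with CH(CH3) at C4 and C15 acetate (C4 epimers, C4 left undefined) | O=C1CCC(=O)C(C)[C@@H]2CC[C@@](C)([C@H](COC(C)=O)[C@@H]3COC(=O)C3)[C@H]12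
F5 | step 18 | C3=C4 enol triflate of F4 | O=C1CCC(OS(=O)(=O)C(F)(F)F)=C(C)[C@@H]2CC[C@@](C)([C@H](COC(C)=O)[C@@H]3COC(=O)C3)[C@H]12
F6 | step 11 | trans-4-(nitromethyl)-5-(1-methylcyclopent-2-en-1-yl)oxan-2-one | C[C@@]1([C@@H]2COC(=O)C[C@H]2C[N+](=O)[O-])CCC=C1
F7 | step 11 | trans-4-formyl-5-(1-methylcyclopent-2-en-1-yl)oxan-2-one | C[C@@]1([C@@H]2COC(=O)C[C@H]2C=O)CCC=C1
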